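- spring: substrate 18 mM; enzyme 3.7 µM; run made earlier
- flask: substrate 37 mM; enzyme 3.7 µM

spring run (percent of the substrate charged)

| time / min | product / % | substrate / % |
|---|---|---|
| 2.00 | 43.8 | 56.1 |
| 4.00 | 59.1 | 39.5 |
| 6.00 | 70.5 | 28.7 |
| 8.00 | 76.0 | 22.5 |
| 10.0 | 77.2 | 18.5 |
| 12.0 | 83.1 | 17.3 |

(each reading ± 1 percentage point)

* apparent order in enzyme when 10% of the substrate are converted (percent change of the rate of making product for one percent more enzyme charged)

- no earlier run changes the charge of enzyme; that part of a forecast is a guess

Your flask has twice the substrate of the spring run at the same enzyme, 3.7 µM, so the readings show me how substrate falls but not what a change in the enzyme charge does. What I can offer is my own reckoning, which follows one enzyme molecule. I suppose that at any instant it is either free and turning substrate over, or paired in a resting dimer, an off-cycle resting state. I call f the fraction of the enzyme charge that is free, so on that supposition the rate at a given conversion goes with f times the charge. If the pairing stays at equilibrium, the paired fraction divided by f squared grows in step with the charge, and differentiating gives the order in enzyme: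

n = 1 / (2 − f)

At f = 1 this gives order 1, and as f nears zero it gives 0.5. No run shows f, so I guess an even split, f = 0.5, and commit to the order at that split, 0.667.

Your hunch, the forecast, stands higher at 1.03: “I expect slightly above 1”. The flask gives 0.71.

    2 enzyme ⇌ resting dimer, settled at all times (K = 1.50 × 10⁵ L mol⁻¹)
    substrate + enzyme → product + enzyme, rate k2*[substrate]^2*[enzyme]/(1 + ([substrate]/Kh2)^2) (35.0 mM, k = 1.80 × 10⁵ L² mol⁻² s⁻¹)

The proof is the same flask without the association of two enzyme to resting dimer, where the order moves from 0.71 to 1.0. At 4.00 min the flask holds 60.0% of the catalyst charged as enzyme and 40.0% as resting dimer, and that f turns 0.667 into 0.714. With twice the enzyme in this flask, the time to 10% conversion changes by a factor of 0.622, beside 0.610 from 2 raised to minus that order.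

Readings and results come from a simulation with constants of no real substance; noise was put on by code.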